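**Plan**
1. Retrosynthesis: cut the aryl ether O–CH2 bond (umbelliferone, joined last), then both ring bonds C1–C2 and C3–C4 of the cyclohexanone in one [4+2] disconnection (ring numbering: C1 = C=O, C2 = CMe2, C3 = CH bearing the chain, C4 = C(Me)OH).
2. Enabling feature: C1 and C4 are para-related oxygenated ring carbons joined by the C5–C6 ethano unit. These are the four carbons and both oxygens of 5-methyl-2-silyloxyfuran, a cheap heteroarene that is dearomatised in the event. C2–C3 with its appendage is the 6,7-alkene of linalool.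
3. Helper: one terminal methyl of linalool is raised to CHO, which activates the alkene and fixes the regiochemistry. It is returned to CH3 after the cycloaddition, in the step that also saturates C5=C6.
4. Forward order: dienophile chain (steps 1–4), diene (step 5), carbocycle by union of the two fragments (step 6), adjustment (steps 7–9), coumarin ether (step 10). The coumarin ring is bought intact.
5. Stereochemistry: the chain carbinol comes from (R)-linalool. The relative configuration at ring C3/C4 comes from the E-enal and an exo transition state, the absolute configuration from a chiral oxazaborolidinium catalyst.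

Key step: step 6

Assumption: the (S)-configured oxazaborolidinium ion is taken to leave the C2-Re/C3-Si face of enal 5 open; if a first run shows the opposite sense, the mirror-image catalyst is used with no other change.

**Step 1**
Reactants: 1 (R)-(−)-linalool
Product: 2 (3R)-3,7-dimethyloct-6-ene-1,3-diol
Conditions: 9-BBN (2.3 equiv), THF, 0 °C to rt; then aq. NaOH, 30% H2O2, 0 °C to rt
Reagents that add atoms: hydrogen peroxide, OO
Why: Hydroboration–oxidation: 9-BBN adds anti-Markovnikov to the monosubstituted vinyl group much faster than to the trisubstituted 6,7-alkene, so the primary alcohol should form with the tertiary carbinol stereocentre untouched.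

**Step 2**
Reactants: 2 (3R)-3,7-dimethyloct-6-ene-1,3-diol
Product: 3 (3R)-1,3-bis[(tert-butyldimethylsilyl)oxy]-3,7-dimethyloct-6-ene
Conditions: TBSOTf (2.6 equiv), 2,6-lutidine (4 equiv), CH2Cl2, −78 to 0 °C
Reagents that add atoms: tert-butyldimethylsilyl trifluoromethanesulfonate, CC(C)(C)[Si](C)(C)OS(=O)(=O)C(F)(F)F
Why: Silyl ether formation with the silyl triflate covers the primary and the hindered tertiary hydroxyl alike, so that neither can quench the Lewis acid or the silyl dienol ether in step 6.

**Step 3**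
Reactants: 3 (3R)-1,3-bis[(tert-butyldimethylsilyl)oxy]-3,7-dimethyloct-6-ene
Product: 4 (2E,6R)-6,8-bis[(tert-butyldimethylsilyl)oxy]-2,6-dimethyloct-2-en-1-ol
Conditions: SeO2 (20 mol %), t-BuOOH (3 equiv), salicylic acid (10 mol %), CH2Cl2, rt
Reagents that add atoms: selenium dioxide, O=[Se]=O (oxygen carrier); tert-butyl hydroperoxide, CC(C)(C)OO (terminal oxygen source)
Why: Sharpless–Riley allylic oxidation (ene reaction, then [2,3]-sigmatropic shift) acts on the only alkene and should oxidise the methyl group trans to the chain with retention of the alkene geometry; any enal 5 formed alongside converges in step 4.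

**Step 4**
Reactants: 4 (2E,6R)-6,8-bis[(tert-butyldimethylsilyl)oxy]-2,6-dimethyloct-2-en-1-ol
Product: 5 (2E,6R)-6,8-bis[(tert-butyldimethylsilyl)oxy]-2,6-dimethyloct-2-enal
Conditions: MnO2 (20 equiv), CH2Cl2, rt
Reagents that add atoms: none
Why: Allylic alcohol oxidation with MnO2 should give the conjugated aldehyde without E/Z isomerisation and without touching the silyl ethers.

**Step 5**
Reactants: 6 alpha-angelica lactone
Product: 7 tert-butyldimethyl[(5-methylfuran-2-yl)oxy]silane
Conditions: TBSOTf (1.1 equiv), Et3N (1.5 equiv), CH2Cl2, 0 °C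
Reagents that add atoms: tert-butyldimethylsilyl trifluoromethanesulfonate, CC(C)(C)[Si](C)(C)OS(=O)(=O)C(F)(F)F
Why: Soft enolisation and O-silylation of the butenolide (silyl dienol ether formation) gives the aromatic 2-silyloxyfuran.

**Step 6**
Reactants: 5 (2E,6R)-6,8-bis[(tert-butyldimethylsilyl)oxy]-2,6-dimethyloct-2-enal, 7 tert-butyldimethyl[(5-methylfuran-2-yl)oxy]silane (1.5 equiv)
Product: 9 (1R,5S,6S)-5-[(tert-butyldimethylsilyl)oxy]-6-[(3R)-3,5-bis[(tert-butyldimethylsilyl)oxy]-3-methylpentyl]-1,5-dimethyl-2-oxocyclohex-3-ene-1-carbaldehyde, via silyloxy-oxanorbornene cycloadduct 8 (not isolated)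
Conditions: (S)-B-(o-tolyl) oxazaborolidine from (S)-alpha,alpha-diphenylprolinol, activated with HNTf2 (20 mol %), Ph3PO (20 mol %), CH2Cl2, −78 to −40 °C; Et3N quench, aq. NaHCO3
Reagents that add atoms: none
Why: Proposed new method: the N-protonated oxazaborolidine binds the formyl oxygen of 5 (s-trans enal, formyl C–H···O contact) and lowers the LUMO at C3, and the HOMO of 7, largest at the methyl-bearing C5, engages it in an asynchronous [4+2] cycloaddition (furan C5 to enal C3 first, then furan C2 to enal C2) to give the 1-silyloxy-7-oxanorbornene 8, whose bridging ketal collapses with O-to-O silyl transfer, releasing the catalyst and leaving the 4-silyloxy enone 9. The closest known reaction types are the thermal [4+2] addition/ring opening of 2-silyloxyfurans with electron-poor alkenes and the oxazaborolidinium-catalysed exo-selective Diels–Alder reactions of 2-methyl-substituted enals with furans and siloxy dienes; their combination on a 2-silyloxyfuran and a trisubstituted enal has not been shown. The carbocycle closes by intermolecular [4+2] cycloaddition (if stepwise, the second bond by 6-exo-trig attack of the boron enolate on the silyloxy-oxocarbenium ion), the oxygen bridge being only transient. C5 and C6 of 9 (ring C4 and C3 of the target) are set together: their relative configuration follows from the E geometry of 5 and the exo (formyl) transition state usual for 2-methyl enals, which puts the side chain anti to the bridging oxygen, and their absolute configuration from the catalyst, which must leave the C2-Re/C3-Si face of the enal open, the chain stereocentre being too remote to interfere. Regioselectivity should be secured by the matched polarity (nucleophilic methyl-bearing furan terminus to the enal beta carbon), and cycloaddition over 1,2-addition to the formyl group by the hindered boron-bound carbonyl and the low temperature. The quaternary centre C1 of 9 forms as one isomer but loses its stereogenicity in step 8.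

**Step 7**
Reactants: 9 (1R,5S,6S)-5-[(tert-butyldimethylsilyl)oxy]-6-[(3R)-3,5-bis[(tert-butyldimethylsilyl)oxy]-3-methylpentyl]-1,5-dimethyl-2-oxocyclohex-3-ene-1-carbaldehyde
Product: 10 (4S,5S,6S)-4-[(tert-butyldimethylsilyl)oxy]-5-[(3R)-3,5-bis[(tert-butyldimethylsilyl)oxy]-3-methylpentyl]-6-(1,3-dithiolan-2-yl)-4,6-dimethylcyclohex-2-en-1-one
Conditions: HSCH2CH2SH (1.3 equiv), Zn(OTf)2 (20 mol %), CH2Cl2, 0 °C to rt
Reagents that add atoms: ethane-1,2-dithiol, SCCS
Why: Lewis-acid-catalysed dithioacetalisation should be chemoselective for the aldehyde over the cross-conjugated ketone next to a quaternary carbon, Zn(OTf)2 being mild enough for the three silyl ethers; the silylated C4 oxygen cannot form a lactol with the cis formyl group.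

**Step 8**
Reactants: 10 (4S,5S,6S)-4-[(tert-butyldimethylsilyl)oxy]-5-[(3R)-3,5-bis[(tert-butyldimethylsilyl)oxy]-3-methylpentyl]-6-(1,3-dithiolan-2-yl)-4,6-dimethylcyclohex-2-en-1-one
Product: 11 (3S,4S)-4-[(tert-butyldimethylsilyl)oxy]-3-[(3R)-3,5-bis[(tert-butyldimethylsilyl)oxy]-3-methylpentyl]-2,2,4-trimethylcyclohexan-1-one
Conditions: Raney Ni (W-2, excess), H2 (1 atm), EtOH, rt
Reagents that add atoms: none
Why: Mozingo-type desulfurisation on Raney Ni turns the dithiolane carbon into the second methyl of the gem-dimethyl centre, and the same hydrogen-laden nickel under H2 should saturate the enone C=C; neither ring stereocentre is alpha to the ketone, so none can epimerise.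

**Step 9**
Reactants: 11 (3S,4S)-4-[(tert-butyldimethylsilyl)oxy]-3-[(3R)-3,5-bis[(tert-butyldimethylsilyl)oxy]-3-methylpentyl]-2,2,4-trimethylcyclohexan-1-one
Product: 12 (3S,4S)-3-[(3R)-3,5-dihydroxy-3-methylpentyl]-4-hydroxy-2,2,4-trimethylcyclohexan-1-one
Conditions: 48% aq. HF, MeCN, 0 °C to rt
Reagents that add atoms: none
Why: Fluoride-driven cleavage of the primary and the two tertiary silyl ethers; the conditions should be mild enough to spare the tertiary alcohols, and the gamma-hydroxy ketone has no retro-aldol path.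

**Step 10**
Reactants: 12 (3S,4S)-3-[(3R)-3,5-dihydroxy-3-methylpentyl]-4-hydroxy-2,2,4-trimethylcyclohexan-1-one, 13 umbelliferone
Product: 14 7-{[(3R)-3-hydroxy-5-[(1S,6S)-6-hydroxy-2,2,6-trimethyl-3-oxocyclohexyl]-3-methylpentyl]oxy}-2H-chromen-2-one (CNP0414652.2)
Conditions: PPh3 (1.3 equiv), DIAD (1.3 equiv), THF, 0 °C to rt
Reagents that add atoms: none
Why: Mitsunobu etherification: only the primary alcohol forms the oxyphosphonium ion and is displaced by the acidic phenol (pKa about 8), the two tertiary alcohols and the ketone being inert, so no stereocentre is touched.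

**Compound list**
1 | (R)-(−)-linalool, (3R)-3,7-dimethylocta-1,6-dien-3-ol | C=C[C@](C)(O)CCC=C(C)C | starting material
2 | (3R)-3,7-dimethyloct-6-ene-1,3-diol | OCC[C@](C)(O)CCC=C(C)C | intermediate
3 | (3R)-1,3-bis[(tert-butyldimethylsilyl)oxy]-3,7-dimethyloct-6-ene | CC(C)=CCC[C@](C)(CCO[Si](C)(C)C(C)(C)C)O[Si](C)(C)C(C)(C)C | intermediate
4 | (2E,6R)-6,8-bis[(tert-butyldimethylsilyl)oxy]-2,6-dimethyloct-2-en-1-ol | OC/C(C)=C/CC[C@](C)(CCO[Si](C)(C)C(C)(C)C)O[Si](C)(C)C(C)(C)C | intermediate
5 | (2E,6R)-6,8-bis[(tert-butyldimethylsilyl)oxy]-2,6-dimethyloct-2-enal | O=C/C(C)=C/CC[C@](C)(CCO[Si](C)(C)C(C)(C)C)O[Si](C)(C)C(C)(C)C | intermediate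
6 | alpha-angelica lactone, 5-methylfuran-2(3H)-one | CC1=CCC(=O)O1 | starting material
7 | tert-butyldimethyl[(5-methylfuran-2-yl)oxy]silane | Cc1ccc(O[Si](C)(C)C(C)(C)C)o1 | intermediate
8 | (1S,2R,3S,4S)-1-[(tert-butyldimethylsilyl)oxy]-3-[(3R)-3,5-bis[(tert-butyldimethylsilyl)oxy]-3-methylpentyl]-2,4-dimethyl-7-oxabicyclo[2.2.1]hept-5-ene-2-carbaldehyde (formyl exo, side chain endo) | C[C@@]12C=C[C@@](O[Si](C)(C)C(C)(C)C)(O1)[C@@](C)(C=O)[C@@H]2CC[C@@](C)(O[Si](C)(C)C(C)(C)C)CCO[Si](C)(C)C(C)(C)C | intermediate (formed in the flask, not isolated)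
9 | (1R,5S,6S)-5-[(tert-butyldimethylsilyl)oxy]-6-[(3R)-3,5-bis[(tert-butyldimethylsilyl)oxy]-3-methylpentyl]-1,5-dimethyl-2-oxocyclohex-3-ene-1-carbaldehyde | O=C1C=C[C@](C)(O[Si](C)(C)C(C)(C)C)[C@@H](CC[C@@](C)(O[Si](C)(C)C(C)(C)C)CCO[Si](C)(C)C(C)(C)C)[C@]1(C)C=O | intermediate
10 | (4S,5S,6S)-4-[(tert-butyldimethylsilyl)oxy]-5-[(3R)-3,5-bis[(tert-butyldimethylsilyl)oxy]-3-methylpentyl]-6-(1,3-dithiolan-2-yl)-4,6-dimethylcyclohex-2-en-1-one | O=C1C=C[C@](C)(O[Si](C)(C)C(C)(C)C)[C@@H](CC[C@@](C)(O[Si](C)(C)C(C)(C)C)CCO[Si](C)(C)C(C)(C)C)[C@]1(C)C2SCCS2 | intermediate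
11 | (3S,4S)-4-[(tert-butyldimethylsilyl)oxy]-3-[(3R)-3,5-bis[(tert-butyldimethylsilyl)oxy]-3-methylpentyl]-2,2,4-trimethylcyclohexan-1-one | O=C1CC[C@](C)(O[Si](C)(C)C(C)(C)C)[C@@H](CC[C@@](C)(O[Si](C)(C)C(C)(C)C)CCO[Si](C)(C)C(C)(C)C)C1(C)C | intermediate
12 | (3S,4S)-3-[(3R)-3,5-dihydroxy-3-methylpentyl]-4-hydroxy-2,2,4-trimethylcyclohexan-1-one | O=C1CC[C@](C)(O)[C@@H](CC[C@@](C)(O)CCO)C1(C)C | intermediate
13 | umbelliferone, 7-hydroxy-2H-chromen-2-one | O=c1ccc2ccc(O)cc2o1 | starting material
14 | 7-{[(3R)-3-hydroxy-5-[(1S,6S)-6-hydroxy-2,2,6-trimethyl-3-oxocyclohexyl]-3-methylpentyl]oxy}-2H-chromen-2-one | CC1(C)C(=O)CC[C@](C)(O)[C@H]1CC[C@@](C)(O)CCOc1ccc2ccc(=O)oc2c1 | target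

**Summary**
Total steps: 10. Longest linear sequence: 9 steps (1 to 14 through steps 1–4 and 6–10).

Steps most likely to fail:

Step 6 (bears the label). What may go wrong: 1,2-addition of the diene to the formyl group (vinylogous Mukaiyama aldol) in place of cycloaddition, protodesilylation of the diene by the acidic catalyst, arrest after the first C–C bond, and insufficient facial discrimination. The fallback uses known chemistry; it sets out from 5 and 7 and comes back at 11. The cycloaddition is run without catalyst under high pressure (about 12 kbar, CH2Cl2, rt), a known way to drive [4+2] additions of furans and 2-silyloxyfurans to sluggish electron-poor alkenes. It should give the exo adducts without facial control, that is 9 together with the (1S,5R,6R) ring diastereomer of 9 F1. The mixture is taken through the conditions of steps 7 and 8, giving 10 with the ring-mirrored dithiolane F2, and then 11 with the ring-mirrored ketone F3. Reduction of this ketone pair with BH3·SMe2 and the (S)-2-methyl-CBS-oxazaborolidine is reagent-controlled and should give the (1R)-carbinol in both series: the trans alcohol F4 from 11 (hydroxyl trans to the side chain) and the cis alcohol F5 from F3 (hydroxyl cis to the side chain). These are ring cis/trans isomers and should separate on silica; Dess–Martin oxidation of F4 returns 11. Catalyst control of the cycloaddition is thus replaced by a reagent-controlled resolution after the ring is made.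

Step 7. What may go wrong: conjugate addition of the thiol to the enone, loss of the formyl group by retro-Claisen cleavage, non-selective thioketalisation of the ring ketone, and over-reduction of the ketone on nickel in the step that follows. The fallback sets out from 9 and comes back at 11, with the formyl group treated as a traceless activating group. K2CO3 in MeOH at rt (retro-Claisen deformylation of the non-enolisable beta-keto aldehyde) should give the deformylated enone F6. LiN(iPr)2 in THF at −78 °C followed by MeI (alpha-prime methylation of the cross-conjugated enolate, the only enolisable position) should give the gem-dimethyl enone F7. Hydrogenation (H2, Pd/C, EtOAc) then gives 11.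

Step 3. What may go wrong: incomplete conversion, over-oxidation, and poor site selectivity among the allylic positions. The fallback sets out from 3 and comes back at 5. Ozonolysis (O3, CH2Cl2/MeOH, −78 °C, then PPh3) should give the aldehyde F8. A Wittig reaction with the stabilised ylide Ph3P=C(CH3)CHO (toluene, 90 °C) should then give 5 with E geometry.

**Further compounds**
F1 | step 6 | (1S,5R,6R)-5-[(tert-butyldimethylsilyl)oxy]-6-[(3R)-3,5-bis[(tert-butyldimethylsilyl)oxy]-3-methylpentyl]-1,5-dimethyl-2-oxocyclohex-3-ene-1-carbaldehyde | O=C1C=C[C@@](C)(O[Si](C)(C)C(C)(C)C)[C@H](CC[C@@](C)(O[Si](C)(C)C(C)(C)C)CCO[Si](C)(C)C(C)(C)C)[C@@]1(C)C=O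
F2 | step 6 | (4R,5R,6R)-4-[(tert-butyldimethylsilyl)oxy]-5-[(3R)-3,5-bis[(tert-butyldimethylsilyl)oxy]-3-methylpentyl]-6-(1,3-dithiolan-2-yl)-4,6-dimethylcyclohex-2-en-1-one | O=C1C=C[C@@](C)(O[Si](C)(C)C(C)(C)C)[C@H](CC[C@@](C)(O[Si](C)(C)C(C)(C)C)CCO[Si](C)(C)C(C)(C)C)[C@@]1(C)C2SCCS2
F3 | step 6 | (3R,4R)-4-[(tert-butyldimethylsilyl)oxy]-3-[(3R)-3,5-bis[(tert-butyldimethylsilyl)oxy]-3-methylpentyl]-2,2,4-trimethylcyclohexan-1-one | O=C1CC[C@@](C)(O[Si](C)(C)C(C)(C)C)[C@H](CC[C@@](C)(O[Si](C)(C)C(C)(C)C)CCO[Si](C)(C)C(C)(C)C)C1(C)C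
F4 | step 6 | (1R,3S,4S)-4-[(tert-butyldimethylsilyl)oxy]-3-[(3R)-3,5-bis[(tert-butyldimethylsilyl)oxy]-3-methylpentyl]-2,2,4-trimethylcyclohexan-1-ol | O[C@@H]1CC[C@](C)(O[Si](C)(C)C(C)(C)C)[C@@H](CC[C@@](C)(O[Si](C)(C)C(C)(C)C)CCO[Si](C)(C)C(C)(C)C)C1(C)C
F5 | step 6 | (1R,3R,4R)-4-[(tert-butyldimethylsilyl)oxy]-3-[(3R)-3,5-bis[(tert-butyldimethylsilyl)oxy]-3-methylpentyl]-2,2,4-trimethylcyclohexan-1-ol | O[C@@H]1CC[C@@](C)(O[Si](C)(C)C(C)(C)C)[C@H](CC[C@@](C)(O[Si](C)(C)C(C)(C)C)CCO[Si](C)(C)C(C)(C)C)C1(C)C
F6 | step 7 | (4S,5S,6S)-4-[(tert-butyldimethylsilyl)oxy]-5-[(3R)-3,5-bis[(tert-butyldimethylsilyl)oxy]-3-methylpentyl]-4,6-dimethylcyclohex-2-en-1-one (6-methyl trans to the side chain; this centre is lost in the next operation) | O=C1C=C[C@](C)(O[Si](C)(C)C(C)(C)C)[C@@H](CC[C@@](C)(O[Si](C)(C)C(C)(C)C)CCO[Si](C)(C)C(C)(C)C)[C@@H]1C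
F7 | step 7 | (4S,5S)-4-[(tert-butyldimethylsilyl)oxy]-5-[(3R)-3,5-bis[(tert-butyldimethylsilyl)oxy]-3-methylpentyl]-4,6,6-trimethylcyclohex-2-en-1-one | O=C1C=C[C@](C)(O[Si](C)(C)C(C)(C)C)[C@@H](CC[C@@](C)(O[Si](C)(C)C(C)(C)C)CCO[Si](C)(C)C(C)(C)C)C1(C)C
F8 | step 3 | (4R)-4,6-bis[(tert-butyldimethylsilyl)oxy]-4-methylhexanal | O=CCC[C@](C)(CCO[Si](C)(C)C(C)(C)C)O[Si](C)(C)C(C)(C)C
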